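No constants are given for these flasks, so what can be said of the gamma run has to be read from the runs before it.

| setting | delta | eta | alpha | epsilon | gamma |
|---|---|---|---|---|---|
| substrate | 80.0 mM | 32.0 mM | 80.0 mM | 120 mM | 170 mM |
| catalyst | 1.60 mM | 1.60 mM | 4.80 mM | 1.60 mM | 1.60 mM |
| time |  |  |  |  | 9.7 min |

- delta run (time / min: [product] / mM): 0.35: 2.8; 1.1: 8.9; 2.0: 16.8; 3.2: 23.9; 4.6: 31.0; 6.1: 36.9; 7.8: 39.9; 9.7: 41.4
- eta run (time / min: [product] / mM): 0.35: 2.7; 1.1: 7.3; 2.0: 10.7; 3.2: 15.6; 4.6: 18.7; 6.1: 21.4; 7.8: 22.2; 9.7: 22.6
- alpha run (time / min: [product] / mM): 0.35: 8.4; 1.1: 23.3; 2.0: 36.4; 3.2: 46.5; 4.6: 50.8; 6.1: 52.9; 7.8: 52.4; 9.7: 52.2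
- epsilon run (time / min: [product] / mM): 0.35: 3.5; 1.1: 10.6; 2.0: 17.9; 3.2: 27.8; 4.6: 34.9; 6.1: 42.0; 7.8: 46.7; 9.7: 49.5

(readings scatter by 0.4 mM)

- how the opening rate goes with [catalyst] round the charge of the delta run: the exponent of the rate at two percent of substrate gone to product
- how the opening rate goes with [substrate] round the charge of the delta run: the exponent of the rate at two percent of substrate gone to product (one fixed amount of product, the same in the runs compared)
- product in the gamma run at 9.7 min, as a share of the substrate charged

- Overall: substrate -> product, with catalyst as catalyst.
- Constant volume, constant temperature.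
- Bound and free are read together.
- An order is taken over about fifteen percent of the charge, up and down.

The neighbour of the gamma run is the epsilon run, which has the same 1.60 mM of catalyst but 120 mM of substrate in place of 170 mM. The delta run stands a step below it at 80.0 mM. Take the opening rate of a run as the product at its second reading over the time of that reading: 8.09 mM min⁻¹ in the delta run and 9.64 mM min⁻¹ in the epsilon run. Neither run ends near its charge, yet both have slowed by 9.7 min: over the last interval the delta run gains 0.789 mM min⁻¹ and the epsilon run 1.47 mM min⁻¹. So the end of each flask can be split into how fast it starts and how long it keeps going.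

In the delta run, 5.12 min is the product at the last reading divided by the opening rate, the working time: the minutes the flask would need at its opening pace to make what it holds. The epsilon run reads 5.14 min, about the same on these single second readings, each with its scatter. The epsilon run ends 1.20 times above the delta run on 1.50 times the charge, and on these readings its opening rate is higher by a factor of 1.19. The eta run, at 70.6% of its charge in product, reads a shorter 3.41 min, so carrying the working time upward to the gamma run is an assumption.

As readings with their scatter, the opening rates give an order of 0.876 in catalyst and, from the eta run to the epsilon run, 0.282 in substrate. The gamma run should then open at 10.6 mM min⁻¹ and, over the working time of the epsilon run, make 54.6 mM, which is 32.1% of its charge.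

The forecast differs slightly from this reckoning, with orders 1 and 0.3 and a share of 33%, holding that “Product at 9.7 min is close to the opening rate times 5 min for delta and epsilon”.

The simulation gives 0.95 in catalyst, 0.20 in substrate and 32.5% of the charge, which is 55.2 mM of product in the gamma run at 9.7 min, and the flask runs by these steps:

    catalyst + substrate ⇌ catalyst-substrate complex, settled at all times (114.0 M⁻¹)
    catalyst-substrate complex ⇌ product + catalyst (6.600 min⁻¹, 159.6 M⁻¹ min⁻¹)
    2 substrate → homo dimer (1.200 M⁻¹ min⁻¹)
    2 catalyst ⇌ resting dimer, settled at all times (1620 M⁻¹)

The rate of the epsilon run, taken where two percent of the delta run's substrate has turned, is 9.5 mM min⁻¹, which is 1.1 times the rate of the delta run at that same amount of product, and with it the working time of the epsilon run reads 5.21 min. With its rate of 6.5 mM min⁻¹ at that point, the eta run reads 3.47 min.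

The data stem from a simulated flask with made-up constants, noise included.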